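# Total synthesis of tonantzitlolone A (27)

**Retrosynthetic overview**
1. 27 ⇐ Yamaguchi acylation of the C3-OH (C(a) in the working labels) of hemiketal 25; 25 ⇐ global desilylation of macrocyclic diketone 24, with transannular δ-hydroxy-ketone hemiketalisation.
2. The 15-membered carbocycle is closed by E-selective RCM (C23=C24) of 21. The C20 ketone comes from a crotylation carbinol that is oxidised late.
3. The C(f)–C(g) acyloin bond joins α-silyloxy aldehyde 12 (proline anti-aldol, Wittig, crotylation, Sharpless epoxidation) to THF aldehyde 19 (methyl geranate, reverse prenylation, Shi epoxidation, 5-exo epoxide opening).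
4. Rings form in the order: THF (step 13), 15-membered carbocycle (step 18), pyranose hemiketal (step 21).

**Assumptions** (one line each)
- 2,2-Dimethoxyacetaldehyde (from its 60% aqueous solution, dried), methyl geranate and (E)-3-methylpent-2-enoic acid are commercial.
- The enantiomers of the Shi ketone, the tartrate and the pinene-derived boranes are chosen to give the configurations shown.
- C(f) of the hemiketal adopts the natural configuration under thermodynamic control.

## Steps

**Step 1**
Reactants: 1 propanal; 2 2,2-dimethoxyacetaldehyde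
Product: 3 (2S,3R)-3-hydroxy-4,4-dimethoxy-2-methylbutanal
Conditions: L-proline (20 mol%), DMF, 4 °C; 1 added by syringe pump over 12 h to 2 (3 equiv)
Reagents that add atoms: none
Why: Enamine-mediated anti-selective cross-aldol (proline-catalysed direct aldol); the non-enolisable acceptor 2 prevents self-aldol, and the Houk–List transition state sets C(a)-OH and C(b)-Me (R,R in the target numbering).

**Step 2**
Reactants: 3; 4 (triphenylphosphoranylidene)acetaldehyde
Product: 5 (2E,4R,5R)-5-hydroxy-6,6-dimethoxy-4-methylhex-2-enal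
Conditions: 4 (1.3 equiv), toluene, 50 °C, crude 3
Reagents that add atoms: none
Why: Wittig olefination with a stabilised ylide gives the E-enal and adds C(d) and C20 without touching C(a) or C(b).

**Step 3**
Reactants: 5
Product: 6 the TBS ether of 5
Conditions: TBSOTf, 2,6-lutidine, CH2Cl2, −78 °C
Reagents that add atoms: TBSOTf, CC(C)(C)[Si](C)(C)OS(=O)(=O)C(F)(F)F
Why: Silyl protection of the secondary alcohol so that the crotylation and Red-Al steps do not touch it.

**Step 4**
Reactants: 6
Product: 7 (3S,4R,5E,7R,8R)-8-(TBSO)-9,9-dimethoxy-3,7-dimethylnona-1,5-dien-4-ol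
Conditions: (E)-crotyl-B(Ipc)2, THF, −78 °C; then NaOH, H2O2, 0 °C
Reagents that add atoms: (E)-crotyldiisopinocampheylborane (pinene enantiomer that gives 3S), C/C=C/CB(C1CC2CC(C2(C)C)C1C)C1CC2CC(C2(C)C)C1C
Why: Brown asymmetric crotylboration (1,2-addition, chair transition state) gives the anti homoallylic alcohol and sets C22 (S); C20 is sacrificial because it is oxidised in step 20.

**Step 5**
Reactants: 7
Product: 8 epoxy alcohol (5S,6S epoxide; 3S,4S,7R,8R)
Conditions: Ti(OiPr)4, L-(+)-DET, TBHP, 4 Å MS, CH2Cl2, −20 °C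
Reagents that add atoms: tert-butyl hydroperoxide, CC(C)(C)OO
Why: Sharpless asymmetric epoxidation (hydroxy-directed) with the matched anti allylic alcohol; the tartrate sets C(d).

**Step 6**
Reactants: 8
Product: 9 1,2-diol with C(c) as CH2
Conditions: Red-Al, THF, 0 °C → rt
Reagents that add atoms: none
Why: Hydride is delivered by the alkoxyaluminate to the distal epoxide carbon C(c) (C3-selective reduction of a 2,3-epoxy alcohol), leaving C(d)-OH with retention.

**Step 7**
Reactants: 9
Product: 10 C(d)-OTBS, C20-OH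
Conditions: TBSCl (1.05 equiv), imidazole, CH2Cl2, −20 °C
Reagents that add atoms: TBSCl, CC(C)(C)[Si](C)(C)Cl
Why: Steric discrimination silylates the less hindered C(d)-OH (flanked by CH2) over the more hindered C20-OH.

**Step 8**
Reactants: 10
Product: 11 C20-OTES
Conditions: TESOTf, 2,6-lutidine, CH2Cl2, −78 °C
Reagents that add atoms: TESOTf, CC[Si](CC)(CC)OS(=O)(=O)C(F)(F)F
Why: C20 is protected as a TES ether that can later be removed selectively in the presence of the TBS ethers.

**Step 9**
Reactants: 11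
Product: 12 W*, the α-silyloxy aldehyde
Conditions: TESOTf, 2,4,6-collidine, CH2Cl2, 0 °C; then H2O
Reagents that add atoms: water, O
Why: Fujioka mild acetal-to-aldehyde conversion (collidinium intermediate) leaves the silyl ethers and C22 untouched.

**Step 10**
Reactants: 13 methyl geranate
Product: 14 methyl (E)-3-methyl-6-oxohex-2-enoate
Conditions: O3 (1.0 equiv), CH2Cl2/MeOH, −78 °C; then PPh3
Reagents that add atoms: ozone, [O-][O+]=O
Why: The electron-rich trisubstituted 6,7-alkene is cleaved chemoselectively over the conjugated enoate (ozonolysis).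

**Step 11**
Reactants: 14
Product: 15 methyl (2E,6S)-6-hydroxy-3,7,7-trimethylnona-2,8-dienoate
Conditions: prenyl-B(Ipc)2, Et2O, −78 °C; ethanolamine work-up
Reagents that add atoms: B-prenyldiisopinocampheylborane, CC(C)=CCB(C1CC2CC(C2(C)C)C1C)C1CC2CC(C2(C)C)C1C
Why: Brown γ-prenylation via a chair transition state builds the CMe2–vinyl unit and the (S)-carbinol C(i).

**Step 12**
Reactants: 15
Product: 16 methyl (2R,3S,6S)-2,3-epoxy-6-hydroxy-3,7,7-trimethylnon-8-enoate
Conditions: Shi fructose-derived ketone (30 mol%), Oxone, K2CO3, Bu4NHSO4, MeCN/DMM, aqueous buffer pH 10.5, 0 °C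
Reagents that add atoms: Oxone, [K+].OOS(=O)(=O)[O-]
Why: Shi organocatalytic dioxirane epoxidation of the E-trisubstituted enoate sets C(h); the vinyl group and free OH are untouched, and C(g) is erased in step 15.

**Step 13**
Reactants: 16
Product: 17 methyl (2R)-2-hydroxy-2-[(2R,5S)-2-methyl-5-(2-methylbut-3-en-2-yl)oxolan-2-yl]acetate
Conditions: CSA (10 mol%), CH2Cl2, 0 °C → rt
Reagents that add atoms: none
Why: Acid-promoted 5-exo-tet opening of the glycidate at the tertiary β-carbon by C(i)-OH, with inversion at C(h), gives the 2,5-cis THF.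

**Step 14**
Reactants: 17
Product: 18 (1S)-1-[(2R,5S)-2-methyl-5-(2-methylbut-3-en-2-yl)oxolan-2-yl]ethane-1,2-diol
Conditions: LiBH4, THF, 0 °C → rt
Reagents that add atoms: none
Why: Chemoselective ester reduction gives the vicinal diol.

**Step 15**
Reactants: 18
Product: 19 (2R,5S)-2-methyl-5-(2-methylbut-3-en-2-yl)oxolane-2-carbaldehyde (E*)
Conditions: NaIO4, THF/H2O, 0 °C → rt
Reagents that add atoms: none
Why: Malaprade glycol cleavage removes C(f) and the C(g) stereocentre, leaving the non-enolisable α-quaternary α-alkoxy aldehyde with C(h) intact.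

**Step 16**
Reactants: 12; 19
Product: 20 acyloin: C(f) ketone, C(g)-OH
Conditions: aminoindanol-derived N-mesityl triazolium BF4 (20 mol%, the enantiomer that delivers the (S)-carbinol C(g)), iPr2NEt (20 mol%), Ti(OiPr)4 (30 mol%), THF, 23 °C, 48 h (19 in excess, 12 limiting)
Reagents that add atoms: none
Why: The Breslow intermediate of donor 12 adds to the more electrophilic, non-enolisable acceptor 19, forming the C(f)–C(g) bond, and Lewis-acid chelation plus the catalyst set C(g)-OH (S). Proposed new method: an NHC-catalysed intermolecular cross-acyloin between two elaborated aliphatic aldehydes, one an α-silyloxy, α-branched donor and the other an α-quaternary THF acceptor, which has not been shown; the transition state chelates the THF oxygen and the carbonyl so that attack occurs syn to the methyl group; the closest known reaction type is the chemoselective cross-benzoin of aliphatic donors with activated acceptors.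

**Step 17**
Reactants: 20
Product: 21 C(g)-OTBS diene
Conditions: TBSOTf, 2,6-lutidine, CH2Cl2, −78 → 0 °C
Reagents that add atoms: TBSOTf, CC(C)(C)[Si](C)(C)OS(=O)(=O)C(F)(F)F
Why: Protecting the hindered α-hydroxy-ketone OH prevents its oxidation in step 20.

**Step 18**
Reactants: 21
Product: 22 15-membered macrocycle with E-C23=C24
Conditions: Hoveyda–Grubbs II (15 mol%), toluene, 1.5 mM, 80 °C
Reagents that add atoms: none
Why: Ring-closing metathesis joins the two terminal vinyl groups, and the E-alkene is favoured in the 15-membered ring.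

**Step 19**
Reactants: 22
Product: 23 C20-OH
Conditions: PPTS (20 mol%), CH2Cl2/MeOH, 0 °C → rt
Reagents that add atoms: none
Why: The labile TES ether is cleaved selectively in the presence of the three TBS ethers.

**Step 20**
Reactants: 23
Product: 24 C20 ketone
Conditions: Dess–Martin periodinane, NaHCO3, CH2Cl2, 0 °C → rt
Reagents that add atoms: none
Why: Buffered Dess–Martin oxidation gives the ketone, and the mild conditions avoid epimerising C22.

**Step 21**
Reactants: 24
Product: 25 desacyl hemiketal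
Conditions: HF·pyridine, pyridine/THF, 23 → 40 °C, 36 h
Reagents that add atoms: none
Why: The three TBS ethers are removed, and the freed C(d)-OH adds to the C(f) ketone to form the 2,6-cis pyranose hemiketal, setting C(f) thermodynamically.

**Step 22**
Reactants: 25; 26 (E)-3-methylpent-2-enoic acid
Product: 27 tonantzitlolone A
Conditions: 2,4,6-Cl3C6H2COCl, Et3N, toluene, then DMAP, 23 °C
Reagents that add atoms: none
Why: Yamaguchi esterification at the only unhindered secondary OH, C(a)-OH (the hemiketal OH and C(g)-OH are tertiary or neopentylic), with equilibrating hemiketal forms funnelled to 27 by Curtin–Hammett.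

## Compound list

| # | Name | SMILES | Role |
|---|---|---|---|
| 1 | propanal | CCC=O | starting material |
| 2 | 2,2-dimethoxyacetaldehyde | COC(OC)C=O | starting material |
| 3 | (2S,3R)-3-hydroxy-4,4-dimethoxy-2-methylbutanal | O=C[C@@H](C)[C@@H](O)C(OC)OC | intermediate |
| 4 | (triphenylphosphoranylidene)acetaldehyde | O=CC=P(c1ccccc1)(c1ccccc1)c1ccccc1 | starting material |
| 5 | (2E,4R,5R)-5-hydroxy-6,6-dimethoxy-4-methylhex-2-enal | O=C/C=C/[C@@H](C)[C@@H](O)C(OC)OC | intermediate |
| 6 | TBS ether of 5 | O=C/C=C/[C@@H](C)[C@@H](O[Si](C)(C)C(C)(C)C)C(OC)OC | intermediate |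
| 7 | (3S,4R,5E,7R,8R)-8-(TBSO)-9,9-dimethoxy-3,7-dimethylnona-1,5-dien-4-ol | C=C[C@H](C)[C@H](O)/C=C/[C@@H](C)[C@@H](O[Si](C)(C)C(C)(C)C)C(OC)OC | intermediate |
| 8 | 5,6-epoxy alcohol from 7 | C=C[C@H](C)[C@H](O)[C@@H]1O[C@H]1[C@@H](C)[C@@H](O[Si](C)(C)C(C)(C)C)C(OC)OC | intermediate |
| 9 | 1,2-diol | C=C[C@H](C)[C@H](O)[C@H](O)C[C@@H](C)[C@@H](O[Si](C)(C)C(C)(C)C)C(OC)OC | intermediate |
| 10 | C(d)-OTBS, C20-OH | C=C[C@H](C)[C@H](O)[C@H](O[Si](C)(C)C(C)(C)C)C[C@@H](C)[C@@H](O[Si](C)(C)C(C)(C)C)C(OC)OC | intermediate |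
| 11 | C20-OTES acetal | C=C[C@H](C)[C@H](O[Si](CC)(CC)CC)[C@H](O[Si](C)(C)C(C)(C)C)C[C@@H](C)[C@@H](O[Si](C)(C)C(C)(C)C)C(OC)OC | intermediate |
| 12 | W* aldehyde | C=C[C@H](C)[C@H](O[Si](CC)(CC)CC)[C@H](O[Si](C)(C)C(C)(C)C)C[C@@H](C)[C@@H](O[Si](C)(C)C(C)(C)C)C=O | intermediate |
| 13 | methyl geranate | COC(=O)/C=C(\C)CCC=C(C)C | starting material |
| 14 | methyl (E)-3-methyl-6-oxohex-2-enoate | COC(=O)/C=C(\C)CCC=O | intermediate |
| 15 | methyl (2E,6S)-6-hydroxy-3,7,7-trimethylnona-2,8-dienoate | COC(=O)/C=C(\C)CC[C@H](O)C(C)(C)C=C | intermediate |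
| 16 | methyl (2R,3S,6S)-2,3-epoxy-6-hydroxy-3,7,7-trimethylnon-8-enoate | COC(=O)[C@@H]1O[C@@]1(C)CC[C@H](O)C(C)(C)C=C | intermediate |
| 17 | THF α-hydroxy ester | COC(=O)[C@H](O)[C@@]1(C)CC[C@H](O1)C(C)(C)C=C | intermediate |
| 18 | THF 1,2-diol | OC[C@H](O)[C@@]1(C)CC[C@H](O1)C(C)(C)C=C | intermediate |
| 19 | E* THF aldehyde | O=C[C@@]1(C)CC[C@H](O1)C(C)(C)C=C | intermediate |
| 20 | acyloin | C=C[C@H](C)[C@H](O[Si](CC)(CC)CC)[C@H](O[Si](C)(C)C(C)(C)C)C[C@@H](C)[C@@H](O[Si](C)(C)C(C)(C)C)C(=O)[C@@H](O)[C@@]1(C)CC[C@H](O1)C(C)(C)C=C | intermediate |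
| 21 | C(g)-OTBS diene | C=C[C@H](C)[C@H](O[Si](CC)(CC)CC)[C@H](O[Si](C)(C)C(C)(C)C)C[C@@H](C)[C@@H](O[Si](C)(C)C(C)(C)C)C(=O)[C@@H](O[Si](C)(C)C(C)(C)C)[C@@]1(C)CC[C@H](O1)C(C)(C)C=C | intermediate |
| 22 | macrocycle | O=C1[C@@H](O[Si](C)(C)C(C)(C)C)[C@@]2(C)CC[C@H](O2)C(C)(C)/C=C/[C@H](C)[C@H](O[Si](CC)(CC)CC)[C@H](O[Si](C)(C)C(C)(C)C)C[C@@H](C)[C@H]1O[Si](C)(C)C(C)(C)C | intermediate |
| 23 | C20-alcohol | O=C1[C@@H](O[Si](C)(C)C(C)(C)C)[C@@]2(C)CC[C@H](O2)C(C)(C)/C=C/[C@H](C)[C@H](O)[C@H](O[Si](C)(C)C(C)(C)C)C[C@@H](C)[C@H]1O[Si](C)(C)C(C)(C)C | intermediate |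
| 24 | C20 ketone | O=C1[C@@H](O[Si](C)(C)C(C)(C)C)[C@@]2(C)CC[C@H](O2)C(C)(C)/C=C/[C@H](C)C(=O)[C@H](O[Si](C)(C)C(C)(C)C)C[C@@H](C)[C@H]1O[Si](C)(C)C(C)(C)C | intermediate |
| 25 | desacyl hemiketal | O[C@@H]1[C@H](C)C[C@H]2O[C@]1(O)[C@@H](O)[C@@]1(C)CC[C@H](O1)C(C)(C)/C=C/[C@H](C)C2=O | intermediate |
| 26 | (E)-3-methylpent-2-enoic acid | CC/C(C)=C/C(=O)O | starting material |
| 27 | tonantzitlolone A | CC/C(C)=C/C(=O)O[C@@H]1[C@H](C)C[C@H]2O[C@]1(O)[C@@H](O)[C@@]1(C)CC[C@H](O1)C(C)(C)/C=C/[C@H](C)C2=O | target |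

## Totals
- Total steps: 22.
- Longest linear sequence: 16 (steps 1–9, then 16–22).

**Three steps most likely to fail**
1. **Step 16 (proposed new NHC cross-acyloin).** Homo-benzoin, epimerisation of C(a) and poor C(g) diastereoselectivity are the risks. Fallback (known chemistry): Corey–Seebach umpolung. Convert 12 to its 1,3-dithiane, lithiate it, and add it to 19 under Cram-chelate control to give the (S) carbinol. Unmask the ketone with PIFA after step 17.
2. **Step 18 (macrocyclic RCM).** The two substrate vinyl groups are hindered (an allylic branch and a neopentyl quaternary carbon). Fallback: macrocyclic Julia–Kocienski olefination. Rebuild the precursor with a PT-sulfone at C23 and the non-enolisable C24 aldehyde, and close with KHMDS in DME at high dilution to give the E-alkene.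
3. **Step 22 (regioselective acylation of an equilibrating hemiketal).** The C(a)-OH is competing with hemiketal forms and hindered OH groups. Fallback: an orthogonal-protection route, with C(d)-OPMB and C(a)-OTBS carried through. Remove the C(a) TBS group, acylate, then remove PMB with DDQ so that hemiketalisation occurs only after the ester is in place.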